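**Plan**

- Atom numbers follow germacranolide usage: ring A is the ten-membered carbocycle C1–C10, ring B the γ-lactone O6–C12(=O)–C11–C7–C6, with C13 the exocyclic methylene, C14 the formyl carbon, C15 the hydroxymethyl carbon and C2′ the α-carbon of the ester side chain.
- Retrosynthetic cuts, in order: the C8–O acyl bond; C11=C13 (back to a Mannich base); then O6–C12 and C5–C6 together in one retro-step (vinyl iodide plus aldehyde and methyl ester); then C1=C10 (olefination), C9–C10 (phosphonate alkylation) and C7–C11 (enolate allylation).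
- Forward: a west C1–C5/C15 iodoalkene aldehyde (from malonate) and an east C6–C10 phosphonate carrying C11/C12 (from malate) are joined at C1=C10. The open-chain dialdehyde then closes ring A and ring B in one operation; the methylene is unveiled, C8 is acylated and C15 is freed.
- Enabling feature: C6 is both the allylic carbinol carbon next to the C4=C5 olefin and the γ-carbon of the lactone. A C5 vinyl nucleophile adding to a C6 aldehyde leaves an alkoxide 1,4 to the C12 ester on C7, so closing ring A triggers closure of ring B. Both olefins are cis within ring A, which folds the chain and makes attack on the C14 enal geometrically impossible.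
- Stereochemistry: C8 from (S)-malic acid; C7 by anti-selective Fráter–Seebach allylation; C6 in the key step; C2′ from (S)-2-methylbutanoic acid; C4=C5 geometry from a decarboxylative elimination and C1=C10 geometry from the Horner–Wadsworth–Emmons reaction.

Key step: step 17

Remark: 10 is carried as a mixture of epimers at the phosphonate carbon and 23–27 as mixtures of epimers at C11; both centres become sp2 (steps 14 and 18), so the mixtures converge.

**East fragment**

Step 1
Reactants: 1 diethyl (S)-malate; 2 allyl bromide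
Product: 3 diethyl (2S,3R)-2-hydroxy-3-(prop-2-en-1-yl)butanedioate
Conditions: LiN(iPr)2 (2.1 equiv), THF, −78 → −20 °C; then 2, −78 → 0 °C
Reagents that add atoms: none
Why: Fráter–Seebach alkylation: the chelated lithium alkoxide–enolate dianion should be allylated on the face opposite the C9 ester group, setting C7 anti to the C8 oxygen, while C8 comes unchanged from (S)-malic acid.

Step 2
Reactants: 3 diethyl (2S,3R)-2-hydroxy-3-(prop-2-en-1-yl)butanedioate
Product: 4 ethyl (2R)-2-[(1S)-1,2-dihydroxyethyl]pent-4-enoate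
Conditions: BH3·SMe2 (1.0 equiv), NaBH4 (5 mol%), THF, 0 → 20 °C; MeOH quench; used at once
Reagents that add atoms: none
Why: Hydroxyl-directed borane reduction (NaBH4-catalysed): the alkoxyborane formed at O8 should deliver hydride only to the adjacent C9 ester, and one equivalent of borane is expected to be captured by the hydroxyl faster than it hydroborates the allyl group.

Step 3
Reactants: 4 ethyl (2R)-2-[(1S)-1,2-dihydroxyethyl]pent-4-enoate
Product: 5 ethyl (2R)-2-[(1S)-1-hydroxy-2-iodoethyl]pent-4-enoate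
Conditions: I2, PPh3, imidazole, CH2Cl2, 0 °C
Reagents that add atoms: iodine, II
Why: Appel-type iodination is selective for the primary hydroxyl of a 1,2-diol and turns C9 into the electrophile needed in step 7 without touching a stereocentre.

Step 4
Reactants: 5 ethyl (2R)-2-[(1S)-1-hydroxy-2-iodoethyl]pent-4-enoate
Product: 6 ethyl (2R)-2-{(1S)-2-iodo-1-[(triethylsilyl)oxy]ethyl}pent-4-enoate
Conditions: Et3SiOTf, 2,6-lutidine, CH2Cl2, −78 °C
Reagents that add atoms: triethylsilyl trifluoromethanesulfonate, CC[Si](CC)(CC)OS(=O)(=O)C(F)(F)F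
Why: Silylation with a silyl triflate masks O8 as a triethylsilyl ether, which blocks lactonization onto C12 later and can be removed in the presence of the tert-butyldiphenylsilyl ether.

Step 5
Reactants: 6 ethyl (2R)-2-{(1S)-2-iodo-1-[(triethylsilyl)oxy]ethyl}pent-4-enoate
Product: 7 (2R)-2-{(1S)-2-iodo-1-[(triethylsilyl)oxy]ethyl}-N-methoxy-N-methylpent-4-enamide
Conditions: MeNH(OMe)·HCl, iPrMgCl, THF, −20 → 0 °C
Reagents that add atoms: N,O-dimethylhydroxylamine hydrochloride, CNOC.Cl
Why: Weinreb amide formation by aminolysis of the ester with the chloromagnesium amide makes C6 a latent aldehyde that can be unmasked in step 16 without touching a methyl ester.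

Step 6
Reactants: 7 (2R)-2-{(1S)-2-iodo-1-[(triethylsilyl)oxy]ethyl}-N-methoxy-N-methylpent-4-enamide
Product: 8 methyl (3R,4S)-5-iodo-3-[methoxy(methyl)carbamoyl]-4-[(triethylsilyl)oxy]pentanoate
Conditions: O3 (dosed to the alkene end-point), CH2Cl2/2.5 M NaOH in MeOH, −78 °C
Reagents that add atoms: ozone, [O-][O+]=O; methanol, CO
Why: Ozonolysis in methanolic NaOH converts the terminal alkene directly into the methyl ester (the methanol hemiacetal of the aldehyde is oxidized by ozone), turning the allyl group into the C11–C12 acetate arm.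

Step 7
Reactants: 8 methyl (3R,4S)-5-iodo-3-[methoxy(methyl)carbamoyl]-4-[(triethylsilyl)oxy]pentanoate; 9 diethyl {2-[methoxy(methyl)amino]-2-oxoethyl}phosphonate
Product: 10 methyl (3R,4R)-6-(diethoxyphosphoryl)-3-[methoxy(methyl)carbamoyl]-7-[methoxy(methyl)amino]-7-oxo-4-[(triethylsilyl)oxy]heptanoate
Conditions: 9 (1.5 equiv), NaH, DMF, 0 °C; then 8, 55 °C
Reagents that add atoms: none
Why: SN2 alkylation of the sodium phosphonate carbanion by the primary iodide forms C9–C10 and installs the Horner–Wadsworth–Emmons reagent; the doubly stabilized carbanion should leave the ester and amide groups alone.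

**West fragment**

Step 8
Reactants: 11 diethyl malonate; 12 2-(2-bromoethyl)-1,3-dioxolane
Product: 13 diethyl 2-[2-(1,3-dioxolan-2-yl)ethyl]propanedioate
Conditions: NaH, 11 (excess), THF/DMF, 0 → 60 °C
Reagents that add atoms: none
Why: Malonic ester alkylation (SN2) attaches the C1–C3 chain, with C1 masked as a dioxolane, to the future C4.

Step 9
Reactants: 13 diethyl 2-[2-(1,3-dioxolan-2-yl)ethyl]propanedioate; 14 iodoform
Product: 15 diethyl 2-(diiodomethyl)-2-[2-(1,3-dioxolan-2-yl)ethyl]propanedioate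
Conditions: NaH, THF, 0 °C; then 14, reflux
Reagents that add atoms: none
Why: C-Diiodomethylation of the malonate enolate with iodoform introduces C5 together with its iodine.

Step 10
Reactants: 15 diethyl 2-(diiodomethyl)-2-[2-(1,3-dioxolan-2-yl)ethyl]propanedioate
Product: 17 (2E)-2-[2-(1,3-dioxolan-2-yl)ethyl]-3-iodoprop-2-enoic acid, via dipotassium (diiodomethyl)malonate 16 (not isolated)
Conditions: KOH, EtOH/H2O, reflux; then cold 1 M HCl to pH 3
Reagents that add atoms: potassium hydroxide, [K+].[OH-]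
Why: Saponification, then decarboxylation with loss of iodide from dicarboxylate 16, should give the β-iodoacrylic acid with iodine trans to the carboxyl group (E), the isomer this decarboxylative elimination is known to give, which places iodine cis to the C3 chain as ring A requires.

Step 11
Reactants: 17 (2E)-2-[2-(1,3-dioxolan-2-yl)ethyl]-3-iodoprop-2-enoic acid
Product: 18 (2E)-2-[2-(1,3-dioxolan-2-yl)ethyl]-3-iodoprop-2-en-1-ol
Conditions: LiAlH4, Et2O, 0 °C
Reagents that add atoms: none
Why: Hydride reduction of the carboxylic acid at low temperature should give the C15 allylic alcohol while leaving the vinyl iodide and the acetal intact.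

Step 12
Reactants: 18 (2E)-2-[2-(1,3-dioxolan-2-yl)ethyl]-3-iodoprop-2-en-1-ol
Product: 19 tert-butyl({(2E)-2-[2-(1,3-dioxolan-2-yl)ethyl]-3-iodoprop-2-en-1-yl}oxy)diphenylsilane
Conditions: tBuPh2SiCl, imidazole, CH2Cl2, 20 °C
Reagents that add atoms: tert-butyl(chloro)diphenylsilane, CC(C)(C)[Si](Cl)(c1ccccc1)c1ccccc1
Why: Silylation protects O15 with a group that should survive every later step and is removed last.

Step 13
Reactants: 19 tert-butyl({(2E)-2-[2-(1,3-dioxolan-2-yl)ethyl]-3-iodoprop-2-en-1-yl}oxy)diphenylsilane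
Product: 20 (4E)-4-{[(tert-butyldiphenylsilyl)oxy]methyl}-5-iodopent-4-enal
Conditions: 1 M HCl, THF, 20 °C
Reagents that add atoms: water, O
Why: Acid-catalysed acetal hydrolysis frees the C1 aldehyde; the silyl ether and the vinyl iodide are stable to dilute acid.

**Union and endgame**

Step 14
Reactants: 10 methyl (3R,4R)-6-(diethoxyphosphoryl)-3-[methoxy(methyl)carbamoyl]-7-[methoxy(methyl)amino]-7-oxo-4-[(triethylsilyl)oxy]heptanoate; 20 (4E)-4-{[(tert-butyldiphenylsilyl)oxy]methyl}-5-iodopent-4-enal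
Product: 21 methyl (3R,4R,6E,10E)-10-{[(tert-butyldiphenylsilyl)oxy]methyl}-11-iodo-3,6-bis[methoxy(methyl)carbamoyl]-4-[(triethylsilyl)oxy]undeca-6,10-dienoate
Conditions: NaH, THF, 0 °C; then 20, 0 → 20 °C
Reagents that add atoms: none
Why: Horner–Wadsworth–Emmons olefination of the α-branched stabilized phosphonate with the unhindered aldehyde should give the trisubstituted enamide with the carbonyl trans to the C2 chain (E), the geometry required at C1=C10.

Step 15
Reactants: 21 methyl (3R,4R,6E,10E)-10-{[(tert-butyldiphenylsilyl)oxy]methyl}-11-iodo-3,6-bis[methoxy(methyl)carbamoyl]-4-[(triethylsilyl)oxy]undeca-6,10-dienoate; 22 N,N-dimethylmethyleneiminium iodide (Eschenmoser's salt)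
Product: 23 methyl (3R,4R,6E,10E)-10-{[(tert-butyldiphenylsilyl)oxy]methyl}-2-[(dimethylamino)methyl]-11-iodo-3,6-bis[methoxy(methyl)carbamoyl]-4-[(triethylsilyl)oxy]undeca-6,10-dienoate
Conditions: LiN(SiMe3)2 (1.2 equiv), THF, −78 °C; then 22, −78 → 0 °C
Reagents that add atoms: none
Why: Mannich reaction: the lithium enolate of the methyl ester, the most acidic and accessible C–H site, is aminomethylated, which installs C13 as a Mannich base stable to the next two steps (C11 configuration is irrelevant).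

Step 16
Reactants: 23 methyl (3R,4R,6E,10E)-10-{[(tert-butyldiphenylsilyl)oxy]methyl}-2-[(dimethylamino)methyl]-11-iodo-3,6-bis[methoxy(methyl)carbamoyl]-4-[(triethylsilyl)oxy]undeca-6,10-dienoate
Product: 24 methyl (3R,4R,6E,10E)-10-{[(tert-butyldiphenylsilyl)oxy]methyl}-2-[(dimethylamino)methyl]-3,6-diformyl-11-iodo-4-[(triethylsilyl)oxy]undeca-6,10-dienoate
Conditions: Cp2Zr(H)Cl (3.2 equiv), THF, 20 °C, 30 min; used at once
Reagents that add atoms: none
Why: Reduction of both Weinreb amides by the zirconium hydride stops at the aldehyde level through stable zirconated hemiaminals and is chemoselective over the methyl ester, so the C6 aldehyde and the C14 enal arise together.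

Step 17
Reactants: 24 methyl (3R,4R,6E,10E)-10-{[(tert-butyldiphenylsilyl)oxy]methyl}-2-[(dimethylamino)methyl]-3,6-diformyl-11-iodo-4-[(triethylsilyl)oxy]undeca-6,10-dienoate
Product: 26 (3aS,4R,6E,10E,11aR)-10-{[(tert-butyldiphenylsilyl)oxy]methyl}-3-[(dimethylamino)methyl]-2-oxo-4-[(triethylsilyl)oxy]-2,3,3a,4,5,8,9,11a-octahydrocyclodeca[b]furan-6-carbaldehyde, via macrocyclic C6 dichlorochromium alkoxide 25 (not isolated)
Conditions: CrCl2 (10 equiv), NiCl2 (0.1 equiv), degassed DMSO, 25 °C, 24 added slowly to a final 2 mM; aq. NH4Cl work-up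
Reagents that add atoms: none
Why: Nozaki–Hiyama–Kishi reaction run as a cascade: zerovalent nickel inserts into the C5–I bond, transmetalation gives a C5 vinyl species of trivalent chromium that adds to the C6 aldehyde, and the C6 chromium alkoxide 25, held 1,4 to the C12 methyl ester, acylates itself with loss of methoxide. The closest known reaction types are the intramolecular vinyl iodide–aldehyde Nozaki–Hiyama–Kishi closure of medium rings and the chromium-mediated 2-(alkoxycarbonyl)allylation of aldehydes, in which the chromium alkoxide lactonizes in the same flask. Ring A closes by 10-exo-trig attack of C5 on the aldehyde carbon and ring B by 5-exo-trig O-acylation. The one new stereocentre, C6, is controlled by C7 and C8 through the ring-A transition state: with the C5–C6–C7–C8 torsion gauche and the C11 branch outside the ring, the aldehyde hydrogen rather than the chromium-bound oxygen should take the sector between C8 and C11, which puts O6 trans to C11 (6R, H6 anti to H7) and agrees with the Felkin–Anh (C8 as large group) and 1,3-anti preferences of this anti α-branched β-silyloxy aldehyde. The step needs chemoselectivity for the C6 aldehyde over the C14 enal and the ester, and ring closure over oligomerization: 1,2-addition to C14 would demand a trans double bond in a seven-membered ring, organochromium reagents do not add to esters, and high dilution with a chain folded by two cis-in-ring olefins favours cyclization.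

Step 18
Reactants: 26 (3aS,4R,6E,10E,11aR)-10-{[(tert-butyldiphenylsilyl)oxy]methyl}-3-[(dimethylamino)methyl]-2-oxo-4-[(triethylsilyl)oxy]-2,3,3a,4,5,8,9,11a-octahydrocyclodeca[b]furan-6-carbaldehyde
Product: 28 (3aS,4R,6E,10E,11aR)-10-{[(tert-butyldiphenylsilyl)oxy]methyl}-3-methylidene-2-oxo-4-[(triethylsilyl)oxy]-2,3,3a,4,5,8,9,11a-octahydrocyclodeca[b]furan-6-carbaldehyde, via quaternary trimethylammonium iodide 27 (not isolated)
Conditions: MeI (excess), CH2Cl2, 20 °C; evaporate; NaHCO3, EtOAc/H2O, 20 °C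
Reagents that add atoms: none
Why: Exhaustive N-methylation followed by E1cB (Hofmann-type) loss of trimethylamine from the quaternized Mannich base unveils the exocyclic C11=C13 methylene without strong base, so the enal and the silyl ethers should survive.

Step 19
Reactants: 28 (3aS,4R,6E,10E,11aR)-10-{[(tert-butyldiphenylsilyl)oxy]methyl}-3-methylidene-2-oxo-4-[(triethylsilyl)oxy]-2,3,3a,4,5,8,9,11a-octahydrocyclodeca[b]furan-6-carbaldehyde
Product: 29 (3aR,4R,6E,10E,11aR)-10-{[(tert-butyldiphenylsilyl)oxy]methyl}-4-hydroxy-3-methylidene-2-oxo-2,3,3a,4,5,8,9,11a-octahydrocyclodeca[b]furan-6-carbaldehyde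
Conditions: HF·pyridine, pyridine, THF, 0 °C
Reagents that add atoms: none
Why: Selective desilylation: under buffered HF·pyridine at 0 °C a triethylsilyl ether is cleaved far faster than a tert-butyldiphenylsilyl ether.

Step 20
Reactants: 29 (3aR,4R,6E,10E,11aR)-10-{[(tert-butyldiphenylsilyl)oxy]methyl}-4-hydroxy-3-methylidene-2-oxo-2,3,3a,4,5,8,9,11a-octahydrocyclodeca[b]furan-6-carbaldehyde; 30 (S)-2-methylbutanoic acid
Product: 31 (3aR,4R,6E,10E,11aR)-10-{[(tert-butyldiphenylsilyl)oxy]methyl}-6-formyl-3-methylidene-2-oxo-2,3,3a,4,5,8,9,11a-octahydrocyclodeca[b]furan-4-yl (2S)-2-methylbutanoate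
Conditions: N,N′-dicyclohexylcarbodiimide, 4-(dimethylamino)pyridine (cat.), CH2Cl2, 0 → 20 °C
Reagents that add atoms: none
Why: Steglich esterification acylates the C8 hydroxyl with the chiral-pool acid under near-neutral conditions that should preserve the α-stereocentre of the acid, the enal and the α-methylene lactone.

Step 21
Reactants: 31 (3aR,4R,6E,10E,11aR)-10-{[(tert-butyldiphenylsilyl)oxy]methyl}-6-formyl-3-methylidene-2-oxo-2,3,3a,4,5,8,9,11a-octahydrocyclodeca[b]furan-4-yl (2S)-2-methylbutanoate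
Product: 32 (3aR,4R,6E,10E,11aR)-6-formyl-10-(hydroxymethyl)-3-methylidene-2-oxo-2,3,3a,4,5,8,9,11a-octahydrocyclodeca[b]furan-4-yl (2S)-2-methylbutanoate
Conditions: HF·pyridine, THF, 20 °C
Reagents that add atoms: none
Why: Fluoride-mediated desilylation in an acidic, non-nucleophilic medium frees the C15 hydroxyl while sparing the α-methylene lactone, the C8 ester and the enal.

**Compound list**

1 | diethyl (S)-malate | CCOC(=O)[C@@H](O)CC(=O)OCC | starting material
2 | allyl bromide | C=CCBr | starting material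
3 | diethyl (2S,3R)-2-hydroxy-3-(prop-2-en-1-yl)butanedioate | CCOC(=O)[C@@H](O)[C@@H](CC=C)C(=O)OCC | intermediate
4 | ethyl (2R)-2-[(1S)-1,2-dihydroxyethyl]pent-4-enoate | OC[C@@H](O)[C@@H](CC=C)C(=O)OCC | intermediate
5 | ethyl (2R)-2-[(1S)-1-hydroxy-2-iodoethyl]pent-4-enoate | IC[C@@H](O)[C@@H](CC=C)C(=O)OCC | intermediate
6 | ethyl (2R)-2-{(1S)-2-iodo-1-[(triethylsilyl)oxy]ethyl}pent-4-enoate | IC[C@@H](O[Si](CC)(CC)CC)[C@@H](CC=C)C(=O)OCC | intermediate
7 | (2R)-2-{(1S)-2-iodo-1-[(triethylsilyl)oxy]ethyl}-N-methoxy-N-methylpent-4-enamide | IC[C@@H](O[Si](CC)(CC)CC)[C@@H](CC=C)C(=O)N(C)OC | intermediate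
8 | methyl (3R,4S)-5-iodo-3-[methoxy(methyl)carbamoyl]-4-[(triethylsilyl)oxy]pentanoate | IC[C@@H](O[Si](CC)(CC)CC)[C@@H](CC(=O)OC)C(=O)N(C)OC | intermediate
9 | diethyl {2-[methoxy(methyl)amino]-2-oxoethyl}phosphonate | CCOP(=O)(OCC)CC(=O)N(C)OC | starting material
10 | methyl (3R,4R)-6-(diethoxyphosphoryl)-3-[methoxy(methyl)carbamoyl]-7-[methoxy(methyl)amino]-7-oxo-4-[(triethylsilyl)oxy]heptanoate (epimers at C6 of the chain) | CCOP(=O)(OCC)C(C[C@@H](O[Si](CC)(CC)CC)[C@@H](CC(=O)OC)C(=O)N(C)OC)C(=O)N(C)OC | intermediate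
11 | diethyl malonate | CCOC(=O)CC(=O)OCC | starting material
12 | 2-(2-bromoethyl)-1,3-dioxolane | BrCCC1OCCO1 | starting material
13 | diethyl 2-[2-(1,3-dioxolan-2-yl)ethyl]propanedioate | CCOC(=O)C(CCC1OCCO1)C(=O)OCC | intermediate
14 | iodoform | IC(I)I | starting material
15 | diethyl 2-(diiodomethyl)-2-[2-(1,3-dioxolan-2-yl)ethyl]propanedioate | CCOC(=O)C(CCC1OCCO1)(C(I)I)C(=O)OCC | intermediate
16 | dipotassium 2-(diiodomethyl)-2-[2-(1,3-dioxolan-2-yl)ethyl]propanedioate | [K+].[K+].[O-]C(=O)C(CCC1OCCO1)(C(I)I)C([O-])=O | intermediate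
17 | (2E)-2-[2-(1,3-dioxolan-2-yl)ethyl]-3-iodoprop-2-enoic acid | I/C=C(/C(=O)O)CCC1OCCO1 | intermediate
18 | (2E)-2-[2-(1,3-dioxolan-2-yl)ethyl]-3-iodoprop-2-en-1-ol | I/C=C(/CO)CCC1OCCO1 | intermediate
19 | tert-butyl({(2E)-2-[2-(1,3-dioxolan-2-yl)ethyl]-3-iodoprop-2-en-1-yl}oxy)diphenylsilane | I/C=C(/CO[Si](c1ccccc1)(c1ccccc1)C(C)(C)C)CCC1OCCO1 | intermediate
20 | (4E)-4-{[(tert-butyldiphenylsilyl)oxy]methyl}-5-iodopent-4-enal | I/C=C(/CO[Si](c1ccccc1)(c1ccccc1)C(C)(C)C)CCC=O | intermediate
21 | methyl (3R,4R,6E,10E)-10-{[(tert-butyldiphenylsilyl)oxy]methyl}-11-iodo-3,6-bis[methoxy(methyl)carbamoyl]-4-[(triethylsilyl)oxy]undeca-6,10-dienoate | I/C=C(/CO[Si](c1ccccc1)(c1ccccc1)C(C)(C)C)CC/C=C(/C(=O)N(C)OC)C[C@@H](O[Si](CC)(CC)CC)[C@@H](CC(=O)OC)C(=O)N(C)OC | intermediate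
22 | N,N-dimethylmethyleneiminium iodide | C=[N+](C)C.[I-] | starting material
23 | methyl (3R,4R,6E,10E)-10-{[(tert-butyldiphenylsilyl)oxy]methyl}-2-[(dimethylamino)methyl]-11-iodo-3,6-bis[methoxy(methyl)carbamoyl]-4-[(triethylsilyl)oxy]undeca-6,10-dienoate (epimers at C2 of the chain) | I/C=C(/CO[Si](c1ccccc1)(c1ccccc1)C(C)(C)C)CC/C=C(/C(=O)N(C)OC)C[C@@H](O[Si](CC)(CC)CC)[C@@H](C(CN(C)C)C(=O)OC)C(=O)N(C)OC | intermediate
24 | methyl (3R,4R,6E,10E)-10-{[(tert-butyldiphenylsilyl)oxy]methyl}-2-[(dimethylamino)methyl]-3,6-diformyl-11-iodo-4-[(triethylsilyl)oxy]undeca-6,10-dienoate (epimers at C2 of the chain) | I/C=C(/CO[Si](c1ccccc1)(c1ccccc1)C(C)(C)C)CC/C=C(/C=O)C[C@@H](O[Si](CC)(CC)CC)[C@@H](C(CN(C)C)C(=O)OC)C=O | intermediate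
25 | C6-O-dichlorochromium alkoxide of the ring-A seco hydroxy ester (6R,7R,8R; ring B still open, methyl ester at C12) | COC(=O)C(CN(C)C)[C@H]1[C@H](O[Cr](Cl)Cl)/C=C(/CO[Si](c2ccccc2)(c2ccccc2)C(C)(C)C)CC/C=C(/C=O)C[C@H]1O[Si](CC)(CC)CC | intermediate
26 | (3aS,4R,6E,10E,11aR)-10-{[(tert-butyldiphenylsilyl)oxy]methyl}-3-[(dimethylamino)methyl]-2-oxo-4-[(triethylsilyl)oxy]-2,3,3a,4,5,8,9,11a-octahydrocyclodeca[b]furan-6-carbaldehyde (epimers at C3) | CN(C)CC1C(=O)O[C@@H]2/C=C(/CO[Si](c3ccccc3)(c3ccccc3)C(C)(C)C)CC/C=C(/C=O)C[C@@H](O[Si](CC)(CC)CC)[C@@H]12 | intermediate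
27 | trimethylammonium iodide of 26 (N-methylated at the C13 nitrogen) | C[N+](C)(C)CC1C(=O)O[C@@H]2/C=C(/CO[Si](c3ccccc3)(c3ccccc3)C(C)(C)C)CC/C=C(/C=O)C[C@@H](O[Si](CC)(CC)CC)[C@@H]12.[I-] | intermediate
28 | (3aS,4R,6E,10E,11aR)-10-{[(tert-butyldiphenylsilyl)oxy]methyl}-3-methylidene-2-oxo-4-[(triethylsilyl)oxy]-2,3,3a,4,5,8,9,11a-octahydrocyclodeca[b]furan-6-carbaldehyde | C=C1C(=O)O[C@@H]2/C=C(/CO[Si](c3ccccc3)(c3ccccc3)C(C)(C)C)CC/C=C(/C=O)C[C@@H](O[Si](CC)(CC)CC)[C@@H]12 | intermediate
29 | (3aR,4R,6E,10E,11aR)-10-{[(tert-butyldiphenylsilyl)oxy]methyl}-4-hydroxy-3-methylidene-2-oxo-2,3,3a,4,5,8,9,11a-octahydrocyclodeca[b]furan-6-carbaldehyde | C=C1C(=O)O[C@@H]2/C=C(/CO[Si](c3ccccc3)(c3ccccc3)C(C)(C)C)CC/C=C(/C=O)C[C@@H](O)[C@@H]12 | intermediate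
30 | (S)-2-methylbutanoic acid | OC(=O)[C@@H](C)CC | starting material
31 | (3aR,4R,6E,10E,11aR)-10-{[(tert-butyldiphenylsilyl)oxy]methyl}-6-formyl-3-methylidene-2-oxo-2,3,3a,4,5,8,9,11a-octahydrocyclodeca[b]furan-4-yl (2S)-2-methylbutanoate | C=C1C(=O)O[C@@H]2/C=C(/CO[Si](c3ccccc3)(c3ccccc3)C(C)(C)C)CC/C=C(/C=O)C[C@@H](OC(=O)[C@@H](C)CC)[C@@H]12 | intermediate
32 | (3aR,4R,6E,10E,11aR)-6-formyl-10-(hydroxymethyl)-3-methylidene-2-oxo-2,3,3a,4,5,8,9,11a-octahydrocyclodeca[b]furan-4-yl (2S)-2-methylbutanoate | C=C1C(=O)O[C@@H]2/C=C(/CO)CC/C=C(/C=O)C[C@@H](OC(=O)[C@@H](C)CC)[C@@H]12 | target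

**Step count and risks**

Total step count: 21. Longest linear sequence: 15 steps (steps 1–7 and 14–21); the west fragment (steps 8–13) joins at step 14.

Steps most likely to fail:

Step 17. The process at risk is facial selectivity of the vinylchromium addition at C6, together with ring closure competing against oligomerization. The fallback sets out from 24 and returns at 26. If the addition favours the other face, the same conditions would give the cis-fused (3aS,4R,6E,10E,11aS)-10-{[(tert-butyldiphenylsilyl)oxy]methyl}-3-[(dimethylamino)methyl]-2-oxo-4-[(triethylsilyl)oxy]-2,3,3a,4,5,8,9,11a-octahydrocyclodeca[b]furan-6-carbaldehyde F1. LiOH in THF/H2O would open F1 to 3-(dimethylamino)-2-[(1S,2S,3E,7E,10R)-4-{[(tert-butyldiphenylsilyl)oxy]methyl}-8-formyl-2-hydroxy-10-[(triethylsilyl)oxy]cyclodeca-3,7-dien-1-yl]propanoic acid F2. A Mitsunobu lactonization (PPh3, diisopropyl azodicarboxylate, toluene, high dilution) would then close ring B by SN2 displacement at C6 with inversion, so that C6 is set by substitution rather than by addition, and would deliver 26.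

Step 14. The process at risk is erosion of olefin geometry in the olefination of the α-branched phosphonate. The fallback sets out from 10 and 20 and returns at 21. Olefination of 10 with aqueous formaldehyde and K2CO3 would give methyl (3R,4R)-3,6-bis[methoxy(methyl)carbamoyl]-4-[(triethylsilyl)oxy]hept-6-enoate F3. Wittig methylenation of 20 (Ph3P=CH2, THF) would give tert-butyl{[(2E)-2-(iodomethylidene)hex-5-en-1-yl]oxy}diphenylsilane F4. Cross-metathesis of F3 and F4 with the second-generation Hoveyda–Grubbs catalyst (CH2Cl2, 40 °C) should then form C1=C10 under thermodynamic control, leading to 21.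

Step 2. The process at risk is competing hydroboration of the allyl group and lactonization of the diol. The fallback sets out from 3 and returns at 6; it differentiates the two esters electronically instead of by hydroxyl delivery. Silylation of 3 (Et3SiOTf, 2,6-lutidine) would give diethyl (2S,3R)-3-(prop-2-en-1-yl)-2-[(triethylsilyl)oxy]butanedioate F5. One equivalent of iBu2AlH at −78 °C should reduce the more electrophilic, chelating α-silyloxy ester to ethyl (2R)-2-{(1S)-2-oxo-1-[(triethylsilyl)oxy]ethyl}pent-4-enoate F6. NaBH4 in EtOH at 0 °C would give ethyl (2R)-2-{(1S)-2-hydroxy-1-[(triethylsilyl)oxy]ethyl}pent-4-enoate F7, and PPh3/I2/imidazole would convert F7 into 6.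

Further compounds
F1 | step 17 | (3aS,4R,6E,10E,11aS)-10-{[(tert-butyldiphenylsilyl)oxy]methyl}-3-[(dimethylamino)methyl]-2-oxo-4-[(triethylsilyl)oxy]-2,3,3a,4,5,8,9,11a-octahydrocyclodeca[b]furan-6-carbaldehyde | CN(C)CC1C(=O)O[C@H]2/C=C(/CO[Si](c3ccccc3)(c3ccccc3)C(C)(C)C)CC/C=C(/C=O)C[C@@H](O[Si](CC)(CC)CC)[C@@H]12
F2 | step 17 | 3-(dimethylamino)-2-[(1S,2S,3E,7E,10R)-4-{[(tert-butyldiphenylsilyl)oxy]methyl}-8-formyl-2-hydroxy-10-[(triethylsilyl)oxy]cyclodeca-3,7-dien-1-yl]propanoic acid | OC(=O)C(CN(C)C)[C@H]1[C@@H](O)/C=C(/CO[Si](c2ccccc2)(c2ccccc2)C(C)(C)C)CC/C=C(/C=O)C[C@H]1O[Si](CC)(CC)CC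
F3 | step 14 | methyl (3R,4R)-3,6-bis[methoxy(methyl)carbamoyl]-4-[(triethylsilyl)oxy]hept-6-enoate | C=C(C(=O)N(C)OC)C[C@@H](O[Si](CC)(CC)CC)[C@@H](CC(=O)OC)C(=O)N(C)OC
F4 | step 14 | tert-butyl{[(2E)-2-(iodomethylidene)hex-5-en-1-yl]oxy}diphenylsilane | I/C=C(/CO[Si](c1ccccc1)(c1ccccc1)C(C)(C)C)CCC=C
F5 | step 2 | diethyl (2S,3R)-3-(prop-2-en-1-yl)-2-[(triethylsilyl)oxy]butanedioate | CCOC(=O)[C@@H](O[Si](CC)(CC)CC)[C@@H](CC=C)C(=O)OCC
F6 | step 2 | ethyl (2R)-2-{(1S)-2-oxo-1-[(triethylsilyl)oxy]ethyl}pent-4-enoate | O=C[C@@H](O[Si](CC)(CC)CC)[C@@H](CC=C)C(=O)OCC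
F7 | step 2 | ethyl (2R)-2-{(1S)-2-hydroxy-1-[(triethylsilyl)oxy]ethyl}pent-4-enoate | OC[C@@H](O[Si](CC)(CC)CC)[C@@H](CC=C)C(=O)OCC
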